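The data were computed with made-up constants, and the scatter is random.

Late in the gamma flask the target reading stands still while most of the starting material sits unused, so the useful sum here is a small correction on one large number.

in all of them: starting material 0.32 M; free catalyst 0.5 mol%
- gamma: reagent 0.95 equiv; second substrate 0.20 equiv; temperature 35 °C; the very flask that is asked about, followed so far
- zeta: reagent 0.64 equiv; second substrate 0.20 equiv; temperature 20 °C; run made earlier
- flask: reagent 0.950 equiv; second substrate 0.200 equiv; temperature 35 °C; time 6.0 h

| gamma: time / h | gamma: target / % | zeta: time / h | zeta: target / % |
|---|---|---|---|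
| 0.333 | 7.3 | 0.133 | 1.4 |
| 1.00 | 10.8 | 0.417 | 4.8 |
| 1.50 | 11.8 | 0.667 | 6.9 |
| 2.50 | 13.0 | 1.00 | 8.4 |
| 4.00 | 13.0 | 1.33 | 10.1 |
| 5.00 | 12.6 | 2.00 | 12.4 |
| 6.00 | 13.1 | 3.00 | 14.2 |

(standard deviation of a reading: 0.3 percentage points)

- amber: at 6.0 h raise the temperature by 20 K, then wait 3.0 h
- grey: at 6.0 h add free catalyst, 100% of the amount charged, then wait 3.0 h
- teal: at 6.0 h add reagent, 50.0% of the amount charged, then wait 3.0 h
- green: change nothing and wait 3.0 h more

- for target the idle complex is counted in
- the volume of additions can be left aside
- the numbers in the tables scatter by 0.3 percentage points (one standard deviation)
- steps thought possible: free catalyst -> spent catalyst; reagent <-> dormant form; free catalyst + target <-> idle complex; starting material + reagent + free catalyst -> free catalyst + target; second substrate + reagent + free catalyst -> free catalyst + second product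

- target, in percent of the starting material first charged, at 6.0 h
- which option adds most target ("none" when 2 percentage points or less is all one gets) (amber / grey / teal / green / none)
- target present, in percent of the starting material first charged, after amber
- target present, in percent of the starting material first charged, after teal

My reckoning treats the plateau as the work of one catalyst charge. The working step takes starting material, reagent and free catalyst together, so the target made goes as c(starting material) · c(reagent) · c(free catalyst) times the catalyst's life. With equivalents and loading held, the percent yield then goes as c(starting material) squared. An error in that concentration therefore counts double, while one in reagent or catalyst counts once. The reading time hardly counts, since 2.50 h and 6.00 h differ by 0.1 percentage points. The reagent charge is no stop either: with the second substrate's full share set aside, 0.750 equiv stands against the starting material.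

The number to know well is the plateau, 12.9%, good to 0.15 points. This is the burst: the target, in percent of starting material, that one whole catalyst charge makes on this recipe. Catalyst still live at a late time meets lower c(starting material) and c(reagent) than the first charge met, so it adds less than burst times its share of the charge, and a gain of 2 points needs a live share above 15.5%. The gap to the plateau closes with a time constant of 0.685 h, and 6.0 h is 8.76 of these, which puts the live share far below that need. Heat, reagent and waiting should then add little, and fresh catalyst less than a burst.

The forecast gives 13% (12.7% to 13.3%) now, 13.2% after amber and 13.2% after teal (each 12.7% to 14.5%), and grey as best, worth 6 to 9 points. Its ground is “temperature-driven catalyst death, not reagent shortage”.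

The flask gives 13.0%, with 13.0% after amber and 13.1% after teal. The best option is grey, at 7.2 points, against 0.055 points for teal and 0.032 points for green.

    free catalyst → spent catalyst (k = 0.0260 min⁻¹, Ea = 105 kJ mol⁻¹)
    reagent ⇌ dormant form (K = 1.30, k = 0.0490 min⁻¹, Ea = 91.0 kJ mol⁻¹, ΔH = −54.0 kJ mol⁻¹)
    free catalyst + target ⇌ idle complex (K = 5.90 M⁻¹, k = 0.0680 M⁻¹ min⁻¹, Ea = 53.0 kJ mol⁻¹, ΔH = 16.0 kJ mol⁻¹)
    starting material + reagent + free catalyst → free catalyst + target (k = 15.0 M⁻² min⁻¹, Ea = 37.0 kJ mol⁻¹)
    second substrate + reagent + free catalyst → free catalyst + second product (k = 33.0 M⁻² min⁻¹, Ea = 52.0 kJ mol⁻¹)
    (constants at 35 °C)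

The gamma flask has come to rest. At 6.00 h spent catalyst is 99.5% of the charge, free catalyst 0.171% and idle complex 0.279%, a live share of 0.450%. A share above 15.5% is the least that could fail the forecast on waiting, and this share lies far below it. The burst sets 0.058 points as a ceiling on what it adds, and the flask run to 60.0 h gains less than that, 0.039 points, with 87% of the starting material still there.

For the same recipe at 0.13 M, the burst scaled by the squared concentration gives 2.13%. The computed flask gives 2.53%.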